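Do not read a stop as an empty flask: Monday's flask stands still with 86.2 % of its starting material left at 12 h.

| setting | Monday's | Sunday's | flask |
|---|---|---|---|
| starting material | 20 mM | 10 mM | 20 mM |
| second substrate | 40 mM | 40 mM | 40.0 mM |
| gas | 1.4 mM (held) | 1.4 mM (held) | 1.4 mM (held) |
| free catalyst | 40 µM | 40 µM | 40 µM |
| remark | the very flask that is asked about, followed so far | run made earlier |  |
| time |  |  | 15 h |

| run | time / min | target / % | starting material / % |
|---|---|---|---|
| Monday's | 180 | 12.8 | 86.7 |
| Monday's | 360 | 13.1 | 86.2 |
| Monday's | 600 | 13.4 | 86.6 |
| Monday's | 720 | 13.5 | 86.2 |
| Sunday's | 8.00 | 1.5 | 98.6 |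
| Sunday's | 20.0 | 3.8 | 95.2 |
| Sunday's | 25.0 | 5.3 | 94.0 |
| Sunday's | 40.0 | 7.6 | 91.8 |

(scatter of a reading: 0.3 percentage points)

- ash: change nothing and wait 5.0 h more
- oak: at 15 h add free catalyst, 100 % of the amount charged, then wait 5.0 h
- cedar: at 15 h add starting material, 50.0 % of the amount charged, then wait 5.0 h
- alder: at 15 h take out 90 % of the target then present, then wait 5.0 h

- removed target is counted in
- at the start none of the gas is in solution
- additions bring no volume worth counting

* target, in percent of the starting material first charged, at 15 h
* which option adds most target ("none" when 2 percentage points or less is all one gets) (ash / oak / cedar / alder / none)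
* target present, with what was taken out counted in, in percent of the starting material first charged, after oak
* target present, with what was taken out counted in, in percent of the starting material first charged, after cedar

Set two times against each other. Take Sunday's opening pace, 7.6 % in 40.0 min. Assume that pace, in percent, does not depend on the charge of starting material, with second substrate and free catalyst as they are in both runs (pseudo-first-order in starting material). Then τw, the time to convert the whole charge at that pace, is 526 min. Divide Monday's last target reading by that pace. This gives τc, the working time of one catalyst charge, 71.1 min. τc is shorter than 180 min, and Monday's target readings run from 12.8 % there to 13.5 % at 720 min.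

Their ratio, 13.5 %, merely returns that reading, so it is no check; it is my estimate of target at 15 h. A fresh charge works for a new τc, which fits inside 5.0 h. It takes that share of the starting material left, so I expect oak to add 12 percentage points. Ash, cedar and alder add no catalyst, and τc is shorter than 15 h, so I expect each to gain less than 2 points and oak to be best.

The forecast says 13.6 % now, oak as best, 26.5 % after oak and 14 % after cedar. Its ground is “a fixed turnover budget of about 68”. My oak gain of 12 points is lower than its 13 points.

    second substrate + reagent + free catalyst → free catalyst + second product (k = 4.06 × 10⁵ /M²/min)
    gas ⇌ reagent, rate k2*(csat - [reagent]) (kL = 0.136 /min)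
    starting material + reagent + free catalyst → free catalyst + target (k = 3.26 × 10⁵ /M²/min)
    target + free catalyst ⇌ isomer of the product + free catalyst, rate k4*[free catalyst]*[target] forward; the back reaction follows from the equilibrium constant (K = 5.40, k = 140 /M/min)
    second substrate + free catalyst → spent catalyst (k = 1.02 /M/min)

Monday's flask gives 12.8 % at 15 h, with free catalyst at 0 %; oak adds 14 points and reaches 27.2 %, and cedar ends at 12.8 %. In Monday's flask, half of the target step's turnover up to 15 h is done by 35.3 min, while the half-life of starting material by that step, at 36.6 min, is 7.0 h. Sunday's flask, left until 15 h, reaches 13.9 % of its own charge against the ratio's 13.5 %; its target then stands at 34.8 per catalyst charged.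

The numbers in the tables stem from a simulated flask for substances that don't exist; the scatter is artificial.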